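**Assumption:** the target has no sp³ stereocentre. Its only stereochemical element is the exocyclic C=C. From the SMILES, C4 and the aryl group are trans across that alkene, so O1 and the aryl are cis, which is (Z). Step 5 sets this geometry.

## Retrosynthetic overview
Numbers are assigned from Step 1 onward.
1. Remove the two aryl methyl ethers in the last step. Protecting the phenols is needed because the phenoxides would shut down the condensation.
2. Disconnect the (Z)-5-arylidene by an aldol condensation between the acidic γ-CH₂ (C5) of a 4-aryl-2(5H)-furanone and 3,5-dibromo-4-methoxybenzaldehyde.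
3. Make the 4-aryl butenolide by Suzuki coupling of the enol tosylate of tetronic acid. The only ring is the butenolide, which comes ready-made from tetronic acid.
4. Install the aryl Br atoms by bromination of the free phenol, while the only other C=C is the electron-poor butenolide alkene.

## Route

**Step 1**
Reactants: 1 tetronic acid; 2 p-toluenesulfonyl chloride
Product: 3 4-(tosyloxy)furan-2(5H)-one
Conditions: TsCl, Et₃N, CH₂Cl₂, 0 °C → rt
Reagents that add atoms: TsCl, Cc1ccc(cc1)S(=O)(=O)Cl (Ts group stays in 3)
Why: The tetronate oxygen is sulfonylated (O-tosylation of a vinylogous acid) to give a stable enol tosylate that is a Suzuki electrophile. No stereocentre is formed.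

**Step 2**
Reactants: 3 4-(tosyloxy)furan-2(5H)-one; 4 4-hydroxyphenylboronic acid
Product: 5 4-(4-hydroxyphenyl)furan-2(5H)-one
Conditions: Pd(PPh₃)₄ (5 mol %), KF, THF/H₂O, 60 °C
Reagents that add atoms: 4, OB(O)c1ccc(O)cc1 (supplies the 4-hydroxyphenyl group)
Why: Suzuki–Miyaura coupling at the C4 enol tosylate. Free phenols are tolerated, and mild KF avoids hydrolysis of the tosylate and lactone.

**Step 3**
Reactants: 5 4-(4-hydroxyphenyl)furan-2(5H)-one; 6 bromine
Product: 7 4-(3,5-dibromo-4-hydroxyphenyl)furan-2(5H)-one
Conditions: Br₂ (2.05 equiv), AcOH, 15–20 °C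
Reagents that add atoms: Br₂, BrBr
Why: Electrophilic aromatic bromination occurs at both positions ortho to the phenol OH. The conjugated butenolide alkene is electron-poor and does not react at rt without base.

**Step 4**
Reactants: 7 phenol; 8 iodomethane
Product: 9 4-(3,5-dibromo-4-methoxyphenyl)furan-2(5H)-one
Conditions: MeI (1.5 equiv), K₂CO₃, acetone, reflux
Reagents that add atoms: MeI, CI (CH₃ stays in 9)
Why: Williamson O-methylation of the acidic 2,6-dibromophenol (pKa ≈ 6). The resulting phenoxide is conjugated with the butenolide, which disfavours C5 deprotonation and C-alkylation.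

**Step 5**
Reactants: 9 butenolide; 10 3,5-dibromo-4-methoxybenzaldehyde
Product: 11 (Z)-5-(3,5-dibromo-4-methoxybenzylidene)-4-(3,5-dibromo-4-methoxyphenyl)furan-2(5H)-one
Conditions: 10 (1.2 equiv), KF/Al₂O₃, MeCN, 60 °C
Reagents that add atoms: 10, COc1c(Br)cc(C=O)cc1Br (aryl-CH= unit stays in 11)
Why: Vinylogous aldol condensation (aldol then E1cB dehydration) through the C5 dienolate. The sp² exocyclic alkene is formed under thermodynamic control. The (Z) isomer, with the aryl cis to O1 and away from the C4 aryl, is sterically favoured and is the only geometry set in the route.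

**Step 6**
Reactants: 11 bis-methyl ether; 12 boron tribromide
Product: 13 Rubrolide A target, (Z)-4,5-bis(3,5-dibromo-4-hydroxyphenyl/benzylidene) butenolide
Conditions: BBr₃ (4 equiv), CH₂Cl₂, −78 → 0 °C, then aq. NaHCO₃ quench
Reagents that add atoms: none (BBr₃, BrB(Br)Br, leaves no atoms in the product; the methyls leave as MeBr)
Why: BBr₃ cleaves aryl methyl ethers (Lewis-acid demethylation) under cold conditions, without the base or nucleophile that would open the enol lactone. The Z-alkene and Ar–Br bonds are untouched.

## Checks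
- **Target match:** Product 13 has a butenolide with C4-aryl and C5=CH-aryl, and both aryls are 3,5-dibromo-4-hydroxyphenyl. Its SMILES is identical to the target, including the "/C(=C/" Z-alkene pattern.
- **Atom balance:**
  - Step 1: C₄H₄O₃ + TsCl → C₁₁H₁₀O₅S.
  - Step 3: C₁₀H₈O₃ + 2 Br₂ → C₁₀H₆Br₂O₃ + 2 HBr.
  - Step 5: C₁₁H₈Br₂O₃ + C₈H₆Br₂O₂ → C₁₉H₁₂Br₄O₄ + H₂O.
  - Step 6: C₁₉H₁₂Br₄O₄ → C₁₇H₈Br₄O₄ + 2 CH₃Br.
- **Functional-group survival:** Ar–Br bonds are never exposed to Pd, because the Suzuki step precedes bromination. Methyl ethers survive Steps 5 and 6 until BBr₃. The lactone survives all steps, provided the BBr₃ step is kept cold.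
- **Stereochemistry:** The Z-alkene is formed in Step 5 and is not touched afterwards, since the final BBr₃ step is non-isomerising.

## Compound list
| No. | Name | SMILES | Role |
|---|---|---|---|
| 1 | Tetronic acid (furan-2,4(3H,5H)-dione) | O=C1CC(=O)OC1 | starting material |
| 2 | p-Toluenesulfonyl chloride | Cc1ccc(cc1)S(=O)(=O)Cl | starting material |
| 3 | 4-(Tosyloxy)furan-2(5H)-one | Cc1ccc(cc1)S(=O)(=O)OC1=CC(=O)OC1 | intermediate |
| 4 | 4-Hydroxyphenylboronic acid | OB(O)c1ccc(O)cc1 | starting material |
| 5 | 4-(4-Hydroxyphenyl)furan-2(5H)-one | O=C1C=C(c2ccc(O)cc2)CO1 | intermediate |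
| 6 | Bromine | BrBr | starting material |
| 7 | 4-(3,5-Dibromo-4-hydroxyphenyl)furan-2(5H)-one | O=C1C=C(c2cc(Br)c(O)c(Br)c2)CO1 | intermediate |
| 8 | Iodomethane | CI | starting material |
| 9 | 4-(3,5-Dibromo-4-methoxyphenyl)furan-2(5H)-one | O=C1C=C(c2cc(Br)c(OC)c(Br)c2)CO1 | intermediate |
| 10 | 3,5-Dibromo-4-methoxybenzaldehyde | COc1c(Br)cc(C=O)cc1Br | starting material |
| 11 | (Z)-5-(3,5-Dibromo-4-methoxybenzylidene)-4-(3,5-dibromo-4-methoxyphenyl)furan-2(5H)-one | O=C1C=C(c2cc(Br)c(OC)c(Br)c2)/C(=C/c2cc(Br)c(OC)c(Br)c2)O1 | intermediate |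
| 12 | Boron tribromide | BrB(Br)Br | starting material (reagent) |
| 13 | Rubrolide A, (Z)-4-(3,5-dibromo-4-hydroxyphenyl)-5-(3,5-dibromo-4-hydroxybenzylidene)furan-2(5H)-one | O=C1C=C(c2cc(Br)c(O)c(Br)c2)/C(=C/c2cc(Br)c(O)c(Br)c2)O1 | target |

**Total steps:** 6. **Longest linear sequence:** 6 (1 → 3 → 5 → 7 → 9 → 11 → 13).

## Three steps most likely to fail
1. **Step 5 (condensation, yield and Z/E ratio).** Base can cause decomposition or give E/Z mixtures.
   - Fallback: a two-stage route via a 2-silyloxyfuran. Treat 9 with TBSOTf/Et₃N, then add 10 in a vinylogous Mukaiyama aldol. Dehydrate the resulting β-silyloxy or hydroxy adduct with MsCl/Et₃N then DBU, which eliminates to the Z-arylidene.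
2. **Step 6 (BBr₃ may open or ionise the enol lactone).**
   - Fallback: swap methyl for MOM protection. Use MOMCl on 7 in Step 4 and on commercial 3,5-dibromo-4-hydroxybenzaldehyde for 10. Remove both MOM groups at the end with HCl/iPrOH or TFA, with no strong Lewis acid.
3. **Step 3 (selective dibromination).** Alkene addition or over-bromination would give the wrong product.
   - Fallback: avoid late aromatic bromination. Start from commercial 3,5-dibromo-4-methoxyacetophenone. Brominate α with CuBr₂, then displace with formate and hydrolyse to the α-hydroxyketone. Treat with triethyl phosphonoacetate/NaH (HWE) and lactonise with acid to give 9 directly, with no Pd and no free-phenol bromination.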